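- A one-step world turns substrate and partner into product over free catalyst and slows only as they deplete, but Monday's run, with substrate still at 82.2 % of its charge, added 5.9 percentage points between 12.0 min and 25.0 min against 11.6 % before, less in a stretch of nearly equal length.

| setting | Wednesday's | Monday's | Friday's | west | north | east | north-west |
|---|---|---|---|---|---|---|---|
| substrate | 1.1 M | 1.1 M | 1.1 M | 1.1 M | 1.1 M | 1.1 M | 1.1 M |
| partner | 0.55 M | 0.83 M | 1.1 M | 1.10 M | 1.10 M | 1.10 M | 1.10 M |
| free catalyst | 55 mM | 55 mM | 28 mM | 55 mM | 55 mM | 55 mM | 55 mM |
| temperature | −5 °C | 25 °C | −5 °C |  | 0 °C | 50 °C | 25 °C |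
| remark | run made earlier | run made earlier | run made earlier | at 0 °C until 1.0 h, from then on at 50 °C |  |  |  |
| time |  |  |  | 1.5 h | 1.5 h | 1.5 h | 1.5 h |

| run | time / min | product / % | substrate / % |
|---|---|---|---|
| Wednesday's | 5.00 | 0.4 | 99.4 |
| Wednesday's | 15.0 | 0.9 | 98.8 |
| Wednesday's | 25.0 | 1.7 | 98.1 |
| Wednesday's | 40.0 | 3.4 | 97.1 |
| Wednesday's | 60.0 | 4.1 | 95.6 |
| Wednesday's | 80.0 | 5.1 | 94.3 |
| Monday's | 1.33 | 2.1 | 97.9 |
| Monday's | 4.00 | 4.5 | 95.5 |
| Monday's | 8.00 | 8.4 | 91.7 |
| Monday's | 12.0 | 11.6 | 88.5 |
| Monday's | 20.0 | 15.4 | 84.3 |
| Monday's | 25.0 | 17.5 | 82.2 |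
| Friday's | 6.00 | 0.5 | 100.2 |
| Friday's | 20.0 | 1.3 | 97.8 |
| Friday's | 30.0 | 2.3 | 98.5 |
| Friday's | 50.0 | 3.0 | 96.6 |
| Friday's | 80.0 | 4.9 | 95.1 |

(each reading ± 0.3 percentage points)



- the flask with the highest amount of product, in percent of the substrate charged ("all alike" if they lie within 1.5 percentage points) (west / north / east / north-west / all alike)
- final product, as a percentage of the substrate charged, in west
- final product, as a percentage of the substrate charged, in north
- final product, as a percentage of the substrate charged, in east
- final product, as a percentage of the substrate charged, in north-west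

- Dividing product by remaining substrate removes the depletion of substrate as a correction, under the assumption of first order in substrate, and gives 0.131 at 12.0 min and 0.212 at 25.0 min.
- The second stretch of Monday's run therefore adds a fraction 0.617 of the first, and if each later stretch keeps that fraction, the series sums to 0.342 for Monday's flask.
- Wednesday's and Friday's runs have nearly equal products of partner and free catalyst and stand at 5.1 % and 4.9 % at 80.0 min, so the pace reads as proportional to partner times free catalyst.
- North-west looks nearly the same as Monday's flask, with the same temperature, substrate and free catalyst, and differs in partner, 1.10 M against 0.83 M.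
- This reckoning, which is not the forecast's, assumes that the fading keeps its pace in both flasks, so north-west climbs further by the ratio of the partner charges, to 0.453.
- That number is the reach, the ratio of product to remaining substrate toward which a flask climbs, and product is then reach over one plus reach, 31.2 % of the substrate charged.
- The fading read from Monday's run has a lifetime of about 25.8 min, and north-west stands for 1.5 h, longer, so this reckoning has north-west end close to its reach, while the sum for Monday's flask, with its smaller partner charge, gives a lower 25.5 %, a reckoned figure, as that run's last reading is 17.5 % at 25.0 min.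
- The forecast names north-west and gives west 21 %, north 15 %, east 14 % and north-west 30 %, slightly below this reckoning, on the ground “I read this as catalyst dying”.

The flasks end at west 24.3 %, north 15.3 %, east 19.1 % and north-west 31.5 %, so north-west holds the most, and east lies 5.1 points above the forecast.

    partner → decomposed reagent (k = 0.00509 s⁻¹, Ea = 92.0 kJ mol⁻¹)
    substrate + partner + free catalyst → product + free catalyst, rate k2*[substrate]*[partner]*[free catalyst]/(1 + ([substrate]/sat2)) (2.96 M, k = 0.0383 M⁻² s⁻¹, Ea = 55.0 kJ mol⁻¹)
    partner + free catalyst → spent catalyst (k = 0.00295 M⁻¹ s⁻¹, Ea = 57.0 kJ mol⁻¹)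
    (constants at 50 °C)

North-west's product over remaining substrate is 0.460 against the reach of 0.453; at 1.50 h that flask holds 0.610 M of decomposed reagent, with partner at 9.76 % of its own charge and free catalyst at 34.8 % of the catalyst charged. The neighbour of north-west with 0.093 M of free catalyst has its reach scaled by the catalyst charges to 0.767, which gives 43.4 %, and that neighbour ends at 43.9 % product.

All runs were computed on assumed constants; scatter was added.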